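**Plan**
- Cuts: first the three C8–O aryl ether bonds (arm E to one syringyl oxygen, unit B to the other, unit A to the guaiacyl oxygen of B). Then O–C7 and O–C7' of the furofuran, and last C7–C8 and C7'–C8'.
- Enabling feature: in the 3,7-dioxabicyclo[3.3.0]octane core each ring-fusion carbon (C8, C8') holds one benzylic carbon (C7, C7') and one oxygenated CH2 (C9, C9'). C9–C8–C8'–C9' is therefore the backbone of a butyrolactone (C2 = C9, C3 = C8, C4 = C8', acetal C5 = C9') with trans benzylic groups and two unlike aryl ends.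
- Forward order: aryl dithiane anion, menthyloxybutenolide and aryl aldehyde are joined in one flask, and no ring forms. The ketone is unmasked, LiAlH4 gives the tetraol, and acid closes both tetrahydrofuran rings together.
- Arms: the allyl group is removed and arm E attached, then the benzyl group is removed and the preassembled A–B arm attached, then all silyl groups are removed.
- Stereochemistry: C8' and C8 are relayed from the crystallised (5S)-menthyl acetal, and C7/C7' come from exo capture of the benzylic cations. C7 of each arm and its pre-inversion C8 come from Evans syn glycolate aldols with (R)- or (S)-4-benzyloxazolidin-2-one. Every arm C8 is inverted in a Mitsunobu etherification, which turns threo into erythro.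

Key step: step 6

Remark (labels): lignan numbering is used for the core; C7/C8/C9 of an arm are its benzylic, ether-bearing and primary carbons; TBS = tert-butyldimethylsilyl.
Remark (assumption): the carbinol carbons made in steps 6 and 8 are expected as epimer mixtures. Compounds 11 and 12 are drawn as one epimer and 13 is written with both carbinol carbons open; all epimers are carried on because step 9 sets both centres afresh.
Remark (assumption): apart from its two phenol protecting groups the core is C2-symmetric, so either syringyl ring may take arm E. The ring freed first (allyl) receives it.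

**Core**

Step 1
Reactants: 1 furfural
Product: 2 5-hydroxyfuran-2(5H)-one (racemic)
Conditions: O2, rose bengal (cat.), MeOH, visible light, rt
Reagents that add atoms: oxygen, O=O
Why: Dye-sensitised singlet-oxygen [4+2] photooxygenation of the furan followed by methanolytic loss of the formyl carbon is the standard entry to this hydroxybutenolide, and no stereocentre is fixed yet.

Step 2
Reactants: 2 5-hydroxyfuran-2(5H)-one; 3 (+)-menthol
Product: 4 (5S)-5-[(1S,2R,5S)-menthyloxy]furan-2(5H)-one
Conditions: neat, 100 °C; crystallisation from petroleum ether, −20 °C; mother liquor re-equilibrated with cat. TsOH and recrystallised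
Reagents that add atoms: none
Why: Thermal acetalisation of the pseudo-acid gives two C5 epimers that interconvert under acid, and the 5S epimer of the (+)-menthol series should crystallise, so the acetal carbon is fixed by crystallisation-driven diastereomer selection.

Step 3
Reactants: 5 syringaldehyde
Product: 6 4-(allyloxy)-3,5-dimethoxybenzaldehyde
Conditions: allyl bromide, K2CO3, DMF, 50 °C
Reagents that add atoms: allyl bromide, C=CCBr
Why: Williamson etherification of an acidic para-formyl phenol with a reactive allylic halide.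

Step 4
Reactants: 5 syringaldehyde
Product: 7 4-(benzyloxy)-3,5-dimethoxybenzaldehyde
Conditions: BnBr, K2CO3, DMF, 50 °C
Reagents that add atoms: benzyl bromide, BrCc1ccccc1
Why: Williamson etherification, which gives the second syringyl unit a phenol protecting group orthogonal to allyl.

Step 5
Reactants: 7 4-(benzyloxy)-3,5-dimethoxybenzaldehyde
Product: 8 2-[4-(benzyloxy)-3,5-dimethoxyphenyl]-1,3-dithiane
Conditions: propane-1,3-dithiol, BF3·OEt2 (cat.), CH2Cl2, 0 °C to rt
Reagents that add atoms: propane-1,3-dithiol, SCCCS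
Why: Lewis-acid-catalysed thioacetalisation turns the aldehyde carbon into an acyl-anion equivalent (umpolung).

Step 6
Reactants: 8 2-[4-(benzyloxy)-3,5-dimethoxyphenyl]-1,3-dithiane; 4 (5S)-5-[(1S,2R,5S)-menthyloxy]furan-2(5H)-one; 6 4-(allyloxy)-3,5-dimethoxybenzaldehyde
Product: 11 (3R,4S,5S)-3-{(R)-[4-(allyloxy)-3,5-dimethoxyphenyl](hydroxy)methyl}-4-{2-[4-(benzyloxy)-3,5-dimethoxyphenyl]-1,3-dithian-2-yl}-5-[(1S,2R,5S)-menthyloxy]dihydrofuran-2(3H)-one, via 2-lithiodithiane 9 (not isolated), via lithium lactone enolate 10 (not isolated)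
Conditions: n-BuLi, THF, −78 to −30 °C; 4, THF, −78 °C; 6, THF, −78 °C; AcOH quench at −78 °C
Reagents that add atoms: none
Why: The sulfur-stabilised benzylic carbanion 9 adds in Michael fashion to C4 of butenolide 4 and the lithium enolate 10 so formed adds to aldehyde 6 in the same flask, making C7'–C8' and then C7–C8; the closest known reaction type is the tandem conjugate addition–aldol of lithiated 2-aryl-1,3-dithianes on 5-alkoxy-2(5H)-furanones. No ring is closed in this step. C8' (lactone C4) is set by attack on the butenolide face anti to the C5 menthyloxy group, and C8 (lactone C3) by approach of the aldehyde anti to the very large dithianyl group just installed, which should give the 3,4-trans-4,5-trans lactone. The carbinol carbon C7 is steered only weakly by the closed lithium aldol transition state and may form as two epimers, which is harmless because step 9 sets it again. The step needs 1,4- over 1,2-addition, which the soft, delocalised and hindered aryl dithiane anion secures at low temperature, and it needs the enolate to be trapped faster than it exchanges protons, which the non-enolisable aldehyde and the cold acidic quench secure.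

Step 7
Reactants: 11 lactone aldol adduct
Product: 12 (3R,4S,5S)-3-{(R)-[4-(allyloxy)-3,5-dimethoxyphenyl](hydroxy)methyl}-4-[4-(benzyloxy)-3,5-dimethoxybenzoyl]-5-[(1S,2R,5S)-menthyloxy]dihydrofuran-2(3H)-one
Conditions: MeI (excess), CaCO3, MeCN/H2O, 45 °C
Reagents that add atoms: water, O
Why: Alkylative dithiane hydrolysis (S-methylation, thionium ion, capture by water) is neutral enough to spare the allyl ether, the menthyl acetal and the β-hydroxy lactone, and C8' has no drive to epimerise because it already lies trans to both ring neighbours.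

Step 8
Reactants: 12 keto lactone acetal
Product: 13 (2S,3S)-1-[4-(allyloxy)-3,5-dimethoxyphenyl]-4-[4-(benzyloxy)-3,5-dimethoxyphenyl]-2,3-bis(hydroxymethyl)butane-1,4-diol (carbinol epimers)
Conditions: LiAlH4, THF, 0 °C to rt; aqueous NaOH work-up
Reagents that add atoms: none
Why: In this exhaustive hydride reduction the aryl ketone gives a carbinol, the lactone opens to the C9 alcohol, and the freed hemiacetal alkoxide expels menthoxide to an aldehyde that is reduced to the C9' alcohol, while C8 and C8' are untouched.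

Step 9
Reactants: 13 tetraol
Product: 14 (7R,7'R,8S,8'S)-4-O-allyl-4'-O-benzylsyringaresinol
Conditions: camphorsulfonic acid (10 mol %), 4 Å molecular sieves, CH2Cl2, 0 °C; Et3N quench at full conversion
Reagents that add atoms: none
Why: In this acid-catalysed double cyclodehydration of SN1 type each para-alkoxybenzylic alcohol ionises and its cation is captured 5-exo by the primary hydroxyl of the neighbouring arm; the 8S,8'S backbone enforces cis fusion and the aryl groups take the convex exo face, which sets 7R and 7'R from either carbinol epimer.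

Step 10
Reactants: 14 allyl benzyl syringaresinol
Product: 15 (7R,7'R,8S,8'S)-4'-O-benzylsyringaresinol (monophenol)
Conditions: Pd(PPh3)4 (5 mol %), morpholine, THF, rt
Reagents that add atoms: none
Why: In this Tsuji–Trost-type deallylation zerovalent palladium ionises the aryl allyl ether to a π-allyl complex that morpholine intercepts, leaving the benzyl ether and the furofuran intact.

**Arms**

Step 11
Reactants: 16 vanillin
Product: 17 4-[(tert-butyldimethylsilyl)oxy]-3-methoxybenzaldehyde
Conditions: TBSCl, imidazole, DMF, rt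
Reagents that add atoms: tert-butyldimethylsilyl chloride, CC(C)(C)[Si](C)(C)Cl
Why: Standard imidazole-promoted silylation of a phenol.

Step 12
Reactants: 18 (R)-4-benzyloxazolidin-2-one
Product: 19 (R)-4-benzyl-3-[(benzyloxy)acetyl]oxazolidin-2-one
Conditions: benzyloxyacetyl chloride, Et3N, DMAP (cat.), CH2Cl2, 0 °C to rt
Reagents that add atoms: benzyloxyacetyl chloride, O=C(Cl)COCc1ccccc1
Why: DMAP-catalysed N-acylation of the purchased auxiliary with an acid chloride.

Step 13
Reactants: 19 (R)-glycolyl imide; 17 silylated vanillin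
Product: 21 (R)-4-benzyl-3-[(2R,3S)-2-(benzyloxy)-3-hydroxy-3-{4-[(tert-butyldimethylsilyl)oxy]-3-methoxyphenyl}propanoyl]oxazolidin-2-one, via Z-dibutylboron enolate 20 (not isolated)
Conditions: Bu2BOTf, Et3N, CH2Cl2, −78 to 0 °C; 17, −78 to 0 °C; pH 7 buffer, MeOH, 30% H2O2, 0 °C
Reagents that add atoms: none
Why: In this Evans syn glycolate aldol the Z-boron enolate reacts through a Zimmerman–Traxler chair on the face away from the benzyl group of the (R)-auxiliary, setting 2R,3S (the later 8S,7S threo pair).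

Step 14
Reactants: 21 syn aldol adduct
Product: 22 (1S,2S)-2-(benzyloxy)-1-{4-[(tert-butyldimethylsilyl)oxy]-3-methoxyphenyl}propane-1,3-diol
Conditions: LiBH4, MeOH (1 equiv), THF, 0 °C
Reagents that add atoms: none
Why: Reductive auxiliary removal with LiBH4 attacks only the exocyclic imide carbonyl and leaves both stereocentres and the aryl silyl ether unchanged.

Step 15
Reactants: 22 (1S,2S)-diol
Product: 23 (1S,2S)-2-(benzyloxy)-1,3-bis[(tert-butyldimethylsilyl)oxy]-1-{4-[(tert-butyldimethylsilyl)oxy]-3-methoxyphenyl}propane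
Conditions: TBSOTf, 2,6-lutidine, CH2Cl2, −78 to 0 °C
Reagents that add atoms: tert-butyldimethylsilyl triflate, CC(C)(C)[Si](C)(C)OS(=O)(=O)C(F)(F)F
Why: Silyl triflate silylation caps the primary and the hindered benzylic hydroxyl in one base-buffered operation.

Step 16
Reactants: 23 tris-silyl benzyl ether
Product: 24 (1S,2S)-1,3-bis[(tert-butyldimethylsilyl)oxy]-1-{4-[(tert-butyldimethylsilyl)oxy]-3-methoxyphenyl}propan-2-ol
Conditions: H2 (1 atm), Pd/C (10 wt %), EtOAc, rt
Reagents that add atoms: none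
Why: Catalytic hydrogenolysis cleaves the only benzyl ether and frees the C8 hydroxyl, the silyl ethers being inert in ethyl acetate.

Step 17
Reactants: 25 (S)-4-benzyloxazolidin-2-one
Product: 26 (S)-4-benzyl-3-[(benzyloxy)acetyl]oxazolidin-2-one
Conditions: benzyloxyacetyl chloride, Et3N, DMAP (cat.), CH2Cl2, 0 °C to rt
Reagents that add atoms: benzyloxyacetyl chloride, O=C(Cl)COCc1ccccc1
Why: DMAP-catalysed N-acylation, the mirror image of step 12.

Step 18
Reactants: 26 (S)-glycolyl imide; 17 silylated vanillin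
Product: 28 (S)-4-benzyl-3-[(2S,3R)-2-(benzyloxy)-3-hydroxy-3-{4-[(tert-butyldimethylsilyl)oxy]-3-methoxyphenyl}propanoyl]oxazolidin-2-one, via Z-dibutylboron enolate 27 (not isolated)
Conditions: Bu2BOTf, Et3N, CH2Cl2, −78 to 0 °C; 17, −78 to 0 °C; pH 7 buffer, MeOH, 30% H2O2, 0 °C
Reagents that add atoms: none
Why: Evans syn glycolate aldol under control of the (S)-auxiliary, setting 2S,3R (the later 8R,7R threo pair).

Step 19
Reactants: 28 syn aldol adduct
Product: 29 (1R,2R)-2-(benzyloxy)-1-{4-[(tert-butyldimethylsilyl)oxy]-3-methoxyphenyl}propane-1,3-diol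
Conditions: LiBH4, MeOH (1 equiv), THF, 0 °C
Reagents that add atoms: none
Why: Reductive auxiliary removal as in step 14, without change at the stereocentres.

Step 20
Reactants: 29 (1R,2R)-diol
Product: 30 (1R,2R)-2-(benzyloxy)-1,3-bis[(tert-butyldimethylsilyl)oxy]-1-{4-[(tert-butyldimethylsilyl)oxy]-3-methoxyphenyl}propane
Conditions: TBSOTf, 2,6-lutidine, CH2Cl2, −78 to 0 °C
Reagents that add atoms: tert-butyldimethylsilyl triflate, CC(C)(C)[Si](C)(C)OS(=O)(=O)C(F)(F)F
Why: Double silyl triflate silylation as in step 15.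

Step 21
Reactants: 30 tris-silyl benzyl ether
Product: 31 (1R,2R)-1,3-bis[(tert-butyldimethylsilyl)oxy]-1-{4-[(tert-butyldimethylsilyl)oxy]-3-methoxyphenyl}propan-2-ol
Conditions: H2 (1 atm), Pd/C (10 wt %), EtOAc, rt
Reagents that add atoms: none
Why: Catalytic hydrogenolysis of the single benzyl ether as in step 16.

Step 22
Reactants: 23 tris-silyl benzyl ether
Product: 32 4-{(1S,2S)-2-(benzyloxy)-1,3-bis[(tert-butyldimethylsilyl)oxy]propyl}-2-methoxyphenol
Conditions: K2CO3 (0.5 equiv), MeOH/THF, rt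
Reagents that add atoms: none
Why: A phenoxide is a far better leaving group from silicon than an alkoxide, so mild carbonate methanolysis removes only the aryl silyl ether.

Step 23
Reactants: 32 unit B phenol; 31 (1R,2R)-alcohol
Product: 33 A–B dimer benzyl ether (unit A 7R,8S with 4-, 7- and 9-OTBS; unit B 7S,8S with 7- and 9-OTBS and 8-OBn)
Conditions: PPh3, DIAD, THF, 0 °C to rt
Reagents that add atoms: none
Why: In this Mitsunobu etherification the guaiacyl phenol displaces the oxyphosphonium group of 31 by SN2 with inversion at C8, turning the threo alcohol into the erythro 7R,8S ether of unit A.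

Step 24
Reactants: 33 A–B dimer benzyl ether
Product: 34 A–B dimer alcohol (free C8 hydroxyl on unit B, 7S,8S)
Conditions: H2 (1 atm), Pd/C (10 wt %), EtOAc, rt
Reagents that add atoms: none
Why: Catalytic hydrogenolysis removes the one benzyl ether, while the alkyl aryl ether at C8 of unit A is not benzylic and stays.

**Assembly**

Step 25
Reactants: 15 monophenol; 24 (1S,2S)-alcohol
Product: 35 4'-O-benzylsyringaresinol carrying silylated arm E (7S,8R) on O-4
Conditions: PPh3, DIAD, THF (about 1 M), sonication, 0 °C to rt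
Reagents that add atoms: none
Why: Mitsunobu etherification with SN2 inversion at C8 (8S to 8R) gives the erythro arm, high concentration with sonication being the established remedy for ortho,ortho-disubstituted phenols.

Step 26
Reactants: 35 benzyl ether carrying arm E
Product: 36 syringaresinol carrying silylated arm E, free 4'-phenol
Conditions: H2 (1 atm), Pd/C (10 wt %), EtOAc, rt, stopped at consumption of 35
Reagents that add atoms: none
Why: Hydrogenolysis of a phenolic benzyl ether is much faster than cleavage of the furofuran C–O bonds or of benzylic silyl ethers, so timely interruption should give the phenol alone.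

Step 27
Reactants: 36 phenol carrying arm E; 34 A–B dimer alcohol
Product: 37 octakis-O-TBS ether of the target
Conditions: PPh3, DIAD, THF (about 1 M), sonication, 0 °C to rt
Reagents that add atoms: none
Why: A second Mitsunobu etherification of a syringyl phenol inverts C8 of unit B (8S to 8R) and so completes the third erythro pair.

Step 28
Reactants: 37 octakis-O-TBS ether
Product: 38 target CNP0316493.2
Conditions: Bu4NF, AcOH (1:1), THF, 0 °C to rt
Reagents that add atoms: none
Why: Acetic-acid-buffered fluoride desilylation removes all eight silyl groups without acid or strong base, so neither the furofuran nor the para-hydroxybenzylic carbinols can epimerise.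

**Compound list**

1 | furfural | O=Cc1ccco1 | starting material
2 | 5-hydroxyfuran-2(5H)-one (racemic) | OC1OC(=O)C=C1 | intermediate
3 | (+)-menthol, (1S,2R,5S) | C[C@H]1CC[C@@H]([C@H](C1)O)C(C)C | starting material
4 | (5S)-5-[(1S,2R,5S)-menthyloxy]furan-2(5H)-one | C[C@H]1CC[C@@H]([C@H](C1)O[C@H]2OC(=O)C=C2)C(C)C | intermediate
5 | syringaldehyde | COc1cc(C=O)cc(OC)c1O | starting material
6 | 4-(allyloxy)-3,5-dimethoxybenzaldehyde | C=CCOc1c(OC)cc(C=O)cc1OC | intermediate
7 | 4-(benzyloxy)-3,5-dimethoxybenzaldehyde | COc1cc(C=O)cc(OC)c1OCc1ccccc1 | intermediate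
8 | 2-[4-(benzyloxy)-3,5-dimethoxyphenyl]-1,3-dithiane | COc1cc(C2SCCCS2)cc(OC)c1OCc1ccccc1 | intermediate
9 | 2-lithio derivative of 8 | [Li]C1(SCCCS1)c1cc(OC)c(OCc2ccccc2)c(OC)c1 | intermediate
10 | lithium enolate of the (4S,5S)-4-dithianyl-5-menthyloxy lactone | C[C@H]1CC[C@@H]([C@H](C1)O[C@H]2OC(O[Li])=C[C@@H]2C3(c4cc(OC)c(OCc5ccccc5)c(OC)c4)SCCCS3)C(C)C | intermediate
11 | (3R,4S,5S)-lactone aldol adduct, carbinol drawn R | C[C@H]1CC[C@@H]([C@H](C1)O[C@H]2OC(=O)[C@@H]([C@@H](O)c3cc(OC)c(OCC=C)c(OC)c3)[C@@H]2C5(c3cc(OC)c(OCc4ccccc4)c(OC)c3)SCCCS5)C(C)C | intermediate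
12 | (3R,4S,5S)-4-aroyl lactone acetal | C[C@H]1CC[C@@H]([C@H](C1)O[C@H]2OC(=O)[C@@H]([C@@H](O)c3cc(OC)c(OCC=C)c(OC)c3)[C@@H]2C(=O)c3cc(OC)c(OCc4ccccc4)c(OC)c3)C(C)C | intermediate
13 | (2S,3S)-tetraol, carbinol epimers | OC[C@@H](C(O)c1cc(OC)c(OCC=C)c(OC)c1)[C@@H](CO)C(O)c1cc(OC)c(OCc2ccccc2)c(OC)c1 | intermediate
14 | (7R,7'R,8S,8'S)-4-O-allyl-4'-O-benzylsyringaresinol | C=CCOc1c(OC)cc([C@@H]2OC[C@@H]3[C@H]2CO[C@H]3c2cc(OC)c(OCc3ccccc3)c(OC)c2)cc1OC | intermediate
15 | (7R,7'R,8S,8'S)-4'-O-benzylsyringaresinol | Oc1c(OC)cc([C@@H]2OC[C@@H]3[C@H]2CO[C@H]3c2cc(OC)c(OCc3ccccc3)c(OC)c2)cc1OC | intermediate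
16 | vanillin | COc1cc(C=O)ccc1O | starting material
17 | 4-(TBS-oxy)-3-methoxybenzaldehyde | COc1cc(C=O)ccc1O[Si](C)(C)C(C)(C)C | intermediate
18 | (R)-4-benzyloxazolidin-2-one | O=C1N[C@H](Cc2ccccc2)CO1 | starting material
19 | (R)-4-benzyl-3-[(benzyloxy)acetyl]oxazolidin-2-one | O=C(COCc1ccccc1)N1[C@H](Cc2ccccc2)COC1=O | intermediate
20 | Z-dibutylboron enolate of 19 | CCCCB(CCCC)O/C(=C\OCc1ccccc1)N1[C@H](Cc2ccccc2)COC1=O | intermediate
21 | (2R,3S) syn aldol adduct on the (R)-auxiliary | COc1cc([C@H](O)[C@H](C(=O)N2[C@H](Cc3ccccc3)COC2=O)OCc2ccccc2)ccc1O[Si](C)(C)C(C)(C)C | intermediate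
22 | (1S,2S)-2-benzyloxy-1-aryl-propane-1,3-diol | COc1cc([C@H](O)[C@H](CO)OCc2ccccc2)ccc1O[Si](C)(C)C(C)(C)C | intermediate
23 | (1S,2S)-tris-TBS 2-benzyl ether | COc1cc([C@H](O[Si](C)(C)C(C)(C)C)[C@H](CO[Si](C)(C)C(C)(C)C)OCc2ccccc2)ccc1O[Si](C)(C)C(C)(C)C | intermediate
24 | (1S,2S)-tris-TBS propan-2-ol | COc1cc([C@H](O[Si](C)(C)C(C)(C)C)[C@H](CO[Si](C)(C)C(C)(C)C)O)ccc1O[Si](C)(C)C(C)(C)C | intermediate
25 | (S)-4-benzyloxazolidin-2-one | O=C1N[C@@H](Cc2ccccc2)CO1 | starting material
26 | (S)-4-benzyl-3-[(benzyloxy)acetyl]oxazolidin-2-one | O=C(COCc1ccccc1)N1[C@@H](Cc2ccccc2)COC1=O | intermediate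
27 | Z-dibutylboron enolate of 26 | CCCCB(CCCC)O/C(=C\OCc1ccccc1)N1[C@@H](Cc2ccccc2)COC1=O | intermediate
28 | (2S,3R) syn aldol adduct on the (S)-auxiliary | COc1cc([C@@H](O)[C@@H](C(=O)N2[C@@H](Cc3ccccc3)COC2=O)OCc2ccccc2)ccc1O[Si](C)(C)C(C)(C)C | intermediate
29 | (1R,2R)-2-benzyloxy-1-aryl-propane-1,3-diol | COc1cc([C@@H](O)[C@@H](CO)OCc2ccccc2)ccc1O[Si](C)(C)C(C)(C)C | intermediate
30 | (1R,2R)-tris-TBS 2-benzyl ether | COc1cc([C@@H](O[Si](C)(C)C(C)(C)C)[C@@H](CO[Si](C)(C)C(C)(C)C)OCc2ccccc2)ccc1O[Si](C)(C)C(C)(C)C | intermediate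
31 | (1R,2R)-tris-TBS propan-2-ol | COc1cc([C@@H](O[Si](C)(C)C(C)(C)C)[C@@H](CO[Si](C)(C)C(C)(C)C)O)ccc1O[Si](C)(C)C(C)(C)C | intermediate
32 | unit B phenol (7S,8S; 8-OBn; 7,9-OTBS) | COc1cc([C@H](O[Si](C)(C)C(C)(C)C)[C@H](CO[Si](C)(C)C(C)(C)C)OCc2ccccc2)ccc1O | intermediate
33 | A–B dimer benzyl ether (A 7R,8S; B 7S,8S) | COc1cc([C@@H](O[Si](C)(C)C(C)(C)C)[C@H](CO[Si](C)(C)C(C)(C)C)Oc2ccc([C@H](O[Si](C)(C)C(C)(C)C)[C@H](CO[Si](C)(C)C(C)(C)C)OCc3ccccc3)cc2OC)ccc1O[Si](C)(C)C(C)(C)C | intermediate
34 | A–B dimer alcohol (A 7R,8S; B 7S,8S) | COc1cc([C@@H](O[Si](C)(C)C(C)(C)C)[C@H](CO[Si](C)(C)C(C)(C)C)Oc2ccc([C@H](O[Si](C)(C)C(C)(C)C)[C@H](CO[Si](C)(C)C(C)(C)C)O)cc2OC)ccc1O[Si](C)(C)C(C)(C)C | intermediate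
35 | 4'-O-benzylsyringaresinol with silylated arm E (7S,8R) | c1ccccc1COc3c(OC)cc([C@@H]4OC[C@@H]5[C@H]4CO[C@H]5c4cc(OC)c(O[C@H](CO[Si](C)(C)C(C)(C)C)[C@@H](O[Si](C)(C)C(C)(C)C)c5ccc(O[Si](C)(C)C(C)(C)C)c(OC)c5)c(OC)c4)cc3OC | intermediate
36 | syringaresinol with silylated arm E, free 4'-phenol | Oc3c(OC)cc([C@@H]4OC[C@@H]5[C@H]4CO[C@H]5c4cc(OC)c(O[C@H](CO[Si](C)(C)C(C)(C)C)[C@@H](O[Si](C)(C)C(C)(C)C)c5ccc(O[Si](C)(C)C(C)(C)C)c(OC)c5)c(OC)c4)cc3OC | intermediate
37 | octakis-O-TBS ether of the target | COc1cc([C@@H](O[Si](C)(C)C(C)(C)C)[C@H](CO[Si](C)(C)C(C)(C)C)Oc2ccc([C@H](O[Si](C)(C)C(C)(C)C)[C@@H](CO[Si](C)(C)C(C)(C)C)Oc3c(OC)cc([C@@H]4OC[C@@H]5[C@H]4CO[C@H]5c4cc(OC)c(O[C@H](CO[Si](C)(C)C(C)(C)C)[C@@H](O[Si](C)(C)C(C)(C)C)c5ccc(O[Si](C)(C)C(C)(C)C)c(OC)c5)c(OC)c4)cc3OC)cc2OC)ccc1O[Si](C)(C)C(C)(C)C | intermediate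
38 | CNP0316493.2 (core 7R,7'R,8S,8'S; A 7R,8S; B 7S,8R; E 7S,8R) | COc1cc([C@@H](O)[C@H](CO)Oc2ccc([C@H](O)[C@@H](CO)Oc3c(OC)cc([C@@H]4OC[C@@H]5[C@H]4CO[C@H]5c4cc(OC)c(O[C@H](CO)[C@@H](O)c5ccc(O)c(OC)c5)c(OC)c4)cc3OC)cc2OC)ccc1O | target

**Totals**

Total step count: 28.
Longest linear sequence: 11 steps (1, 2, 6, 7, 8, 9, 10, 25, 26, 27, 28).

**Steps most likely to fail**

**1. Step 25, the first etherification of a 2,6-dimethoxyphenol.** The doubly ortho-substituted phenoxide may attack the oxyphosphonium salt of the flanked secondary alcohol too slowly. Elimination, silyl migration or participation of the electron-rich aryl group, with loss of clean inversion, could then take over.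

The fallback forms the C7–C8 bond instead of the C8–O bond. It sets out from 15 and returns at 35.
- Oxazolidinone 25 is acylated (n-BuLi, bromoacetyl bromide, THF, −78 °C) to (S)-4-benzyl-3-(bromoacetyl)oxazolidin-2-one F1.
- Phenol 15 is alkylated at the unhindered CH2Br of that reagent (K2CO3, acetone) to the core aryloxyacetyl imide F2.
- Enolisation with Bu2BOTf/Et3N and addition of aldehyde 17 should give the Evans syn adduct F3 (7R,8R after reduction).
- LiBH4 gives the threo diol F4.
- TBSCl/imidazole silylates only the primary hydroxyl, giving the threo 9-O-TBS alcohol F5.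
- A Mitsunobu esterification with 4-nitrobenzoic acid inverts C7 to the erythro 4-nitrobenzoate F6.
- K2CO3/MeOH removes the ester and the phenolic silyl group, giving the erythro phenol alcohol F7.
- TBSOTf/2,6-lutidine then leads to 35.

**2. Step 9, the double ring closure.** A benzylic cation may be captured by the other benzylic hydroxyl, closing a 2,5-diaryl tetrahydrofuran. Prolonged acid contact may also epimerise C7 or C7' after closure.

The fallback closes the rings one at a time with C7' kept masked. It sets out from 11 and returns at 14.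
- LiAlH4 reduces 11 directly to the dithianyl triol F8.
- Catalytic camphorsulfonic acid can then close only the C7–O–C9' ring. This should give the monocyclic dithianyl tetrahydrofuran F9, with the aryl group on the face opposite to both neighbouring substituents.
- MeI/CaCO3 in aqueous MeCN unmasks the aryl ketone F10, which is held in the cis form by its hemiketal.
- NaBH4 gives the benzylic alcohol F11.
- A brief second acid treatment closes the remaining ring to 14.

**3. Step 6, the three-component coupling.** The enolate may exchange protons before it meets the aldehyde, the lithium aldolate may revert on warming, or some 1,2-addition may occur.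

The fallback makes the same two bonds in two separate operations with a different enolate metal. It sets out from 8 and 4 and returns at 11.
- The conjugate addition is quenched with AcOH and the 4-dithianyl lactone F12 is isolated.
- The lactone is deprotonated with LDA (THF, −78 °C) and transmetallated with ZnCl2.
- The zinc enolate, whose aldolate resists reversal, is combined with aldehyde 6. The aldehyde again approaches anti to the dithianyl group and gives 11.

**Further compounds**

F1 | step 25 | (S)-4-benzyl-3-(bromoacetyl)oxazolidin-2-one | O=C(CBr)N1[C@@H](Cc2ccccc2)COC1=O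
F2 | step 25 | core aryloxyacetyl imide | c1ccccc1COc3c(OC)cc([C@@H]4OC[C@@H]5[C@H]4CO[C@H]5c4cc(OC)c(OCC(=O)N5[C@@H](Cc6ccccc6)COC5=O)c(OC)c4)cc3OC
F3 | step 25 | Evans syn adduct (2S,3R on the imide) | c1ccccc1COc3c(OC)cc([C@@H]4OC[C@@H]5[C@H]4CO[C@H]5c4cc(OC)c(O[C@H](C(=O)N5[C@@H](Cc6ccccc6)COC5=O)[C@H](O)c5ccc(O[Si](C)(C)C(C)(C)C)c(OC)c5)c(OC)c4)cc3OC
F4 | step 25 | threo diol (7R,8R) | c1ccccc1COc3c(OC)cc([C@@H]4OC[C@@H]5[C@H]4CO[C@H]5c4cc(OC)c(O[C@H](CO)[C@H](O)c5ccc(O[Si](C)(C)C(C)(C)C)c(OC)c5)c(OC)c4)cc3OC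
F5 | step 25 | threo 9-O-TBS alcohol (7R,8R) | c1ccccc1COc3c(OC)cc([C@@H]4OC[C@@H]5[C@H]4CO[C@H]5c4cc(OC)c(O[C@H](CO[Si](C)(C)C(C)(C)C)[C@H](O)c5ccc(O[Si](C)(C)C(C)(C)C)c(OC)c5)c(OC)c4)cc3OC
F6 | step 25 | erythro 4-nitrobenzoate (7S,8R) | c1ccccc1COc3c(OC)cc([C@@H]4OC[C@@H]5[C@H]4CO[C@H]5c4cc(OC)c(O[C@H](CO[Si](C)(C)C(C)(C)C)[C@@H](OC(=O)c5ccc(cc5)[N+](=O)[O-])c5ccc(O[Si](C)(C)C(C)(C)C)c(OC)c5)c(OC)c4)cc3OC
F7 | step 25 | erythro phenol alcohol (7S,8R) | c1ccccc1COc3c(OC)cc([C@@H]4OC[C@@H]5[C@H]4CO[C@H]5c4cc(OC)c(O[C@H](CO[Si](C)(C)C(C)(C)C)[C@@H](O)c5ccc(O)c(OC)c5)c(OC)c4)cc3OC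
F8 | step 9 | dithianyl triol (8S,8'S, carbinol as drawn in 11) | OC[C@@H]([C@@H](O)c1cc(OC)c(OCC=C)c(OC)c1)[C@@H](CO)C1(c2cc(OC)c(OCc3ccccc3)c(OC)c2)SCCCS1
F9 | step 9 | monocyclic dithianyl tetrahydrofuran (7R,8S,8'S) | C=CCOc1c(OC)cc([C@@H]2OC[C@@H](C3(c4cc(OC)c(OCc5ccccc5)c(OC)c4)SCCCS3)[C@H]2CO)cc1OC
F10 | step 9 | aryl ketone (7R,8S,8'S, open keto form) | C=CCOc1c(OC)cc([C@@H]2OC[C@@H](C(=O)c3cc(OC)c(OCc4ccccc4)c(OC)c3)[C@H]2CO)cc1OC
F11 | step 9 | benzylic alcohol (7R,8S,8'S, C7' epimers) | C=CCOc1c(OC)cc([C@@H]2OC[C@@H](C(O)c3cc(OC)c(OCc4ccccc4)c(OC)c3)[C@H]2CO)cc1OC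
F12 | step 6 | (4S,5S)-4-dithianyl lactone | C[C@H]1CC[C@@H]([C@H](C1)O[C@H]2OC(=O)C[C@@H]2C3(c4cc(OC)c(OCc5ccccc5)c(OC)c4)SCCCS3)C(C)C
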